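**Retrosynthetic overview**
1. The quinone and the 8-OH are unmasked last: ring B is carried as a bis-benzyl hydroquinone and ring A as an 8-O-benzyl ether (one hydrogenolysis, then mild oxidation).
2. Key disconnection O1–C2: ring C (the only ring made) and the C3 stereocentre come from one enantioselective anti-Markovnikov 6-endo hydroetherification of a 2-(2-arylallyl)phenol.
3. The allylphenol comes from an aromatic Claisen rearrangement of an aryl 2-arylallyl ether, made by Mitsunobu union of a ring A phenol and a ring B allylic alcohol.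
4. Ring A phenol: from 2-hydroxy-3,4-dimethoxybenzaldehyde (benzylation, Dakin-type oxidation). Ring B allylic alcohol: from 2,3-dimethoxyphenol (quinone, reductive benzylation, bromination, arylmagnesium addition to propargyl alcohol).
5. Ring order: rings A and B are bought as benzene rings; ring C is closed in step 9; the quinone is formed in step 10.

Assumption: the target SMILES encodes (3S) (CIP order CH2O > quinonyl > CH2Ar > H); the enantiomer of the new thiol catalyst in step 9 is taken to be the one that gives (3S), which must be fixed by experiment.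

**Route**

Step 1
Reactants: 1 2-hydroxy-3,4-dimethoxybenzaldehyde
Product: 2 2-(benzyloxy)-3,4-dimethoxybenzaldehyde
Conditions: BnBr, K2CO3, DMF, 60 °C
Reagents that add atoms: benzyl bromide, BrCc1ccccc1
Why: Williamson ether synthesis on the only phenol; this oxygen becomes the 8-OH and the benzyl group leaves in step 10.

Step 2
Reactants: 2 2-(benzyloxy)-3,4-dimethoxybenzaldehyde
Product: 4 2-(benzyloxy)-3,4-dimethoxyphenol, via aryl formate 3 (not isolated)
Conditions: mCPBA, CH2Cl2, 0 °C to rt; then K2CO3 (cat.), MeOH, rt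
Reagents that add atoms: 3-chloroperoxybenzoic acid (mCPBA), OOC(=O)c1cccc(Cl)c1
Why: Baeyer–Villiger (Dakin-type) oxidation, in which the electron-rich aryl group migrates to give the formate, followed by methanolysis to the phenol that will become O1.

Step 3
Reactants: 5 2,3-dimethoxyphenol
Product: 6 2,3-dimethoxy-1,4-benzoquinone
Conditions: O2 (1 atm), Co(salen) [Co(C16H14N2O2), divalent cobalt] (5 mol%), DMF, rt
Reagents that add atoms: dioxygen, O=O
Why: cobalt–salen catalysed aerobic oxidation of a phenol with a free para position to the para-quinone, the standard entry to 2,3-dimethoxyquinones.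

Step 4
Reactants: 6 2,3-dimethoxy-1,4-benzoquinone
Product: 8 1,4-bis(benzyloxy)-2,3-dimethoxybenzene, via 2,3-dimethoxyhydroquinone 7 (not isolated)
Conditions: Na2S2O4, EtOAc/H2O, rt; then BnBr, K2CO3, DMF, 50 °C, Ar
Reagents that add atoms: benzyl bromide, BrCc1ccccc1
Why: dithionite reduction of the quinone followed by double Williamson etherification of the air-sensitive hydroquinone (reductive benzylation).

Step 5
Reactants: 8 1,4-bis(benzyloxy)-2,3-dimethoxybenzene
Product: 9 1,4-bis(benzyloxy)-5-bromo-2,3-dimethoxybenzene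
Conditions: NBS (1.0 equiv), MeCN, 0 °C to rt
Reagents that add atoms: N-bromosuccinimide, O=C1CCC(=O)N1Br
Why: electrophilic aromatic bromination of a tetra-alkoxybenzene whose two free positions are equivalent, so only one monobromide can form.

Step 6
Reactants: 9 1,4-bis(benzyloxy)-5-bromo-2,3-dimethoxybenzene; 10 prop-2-yn-1-ol
Product: 12 2-[2,5-bis(benzyloxy)-3,4-dimethoxyphenyl]prop-2-en-1-ol, via arylmagnesium bromide 11 (not isolated)
Conditions: Mg, THF, 50 °C; then BrMgOCH2C≡CH (from 10 + EtMgBr, THF, 0 °C), CuI (10 mol%), THF/toluene, 60 °C; aq. NH4Cl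
Reagents that add atoms: none
Why: copper-catalysed, alkoxide-directed carbomagnesiation of propargyl alcohol puts the aryl group on the internal alkyne carbon (magnesium on the terminal carbon in a five-membered chelate), and protonation gives the 2-arylallyl alcohol.

Step 7
Reactants: 4 2-(benzyloxy)-3,4-dimethoxyphenol; 12 2-[2,5-bis(benzyloxy)-3,4-dimethoxyphenyl]prop-2-en-1-ol
Product: 13 2-(benzyloxy)-1-({2-[2,5-bis(benzyloxy)-3,4-dimethoxyphenyl]prop-2-en-1-yl}oxy)-3,4-dimethoxybenzene
Conditions: PPh3, DIAD, THF, 0 °C to rt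
Reagents that add atoms: none
Why: Mitsunobu etherification of a primary allylic alcohol with a phenol; direct and allylically transposed attack give the same ether because the allyl unit is symmetric.

Step 8
Reactants: 13 2-(benzyloxy)-1-({2-[2,5-bis(benzyloxy)-3,4-dimethoxyphenyl]prop-2-en-1-yl}oxy)-3,4-dimethoxybenzene
Product: 14 2-(benzyloxy)-6-{2-[2,5-bis(benzyloxy)-3,4-dimethoxyphenyl]prop-2-en-1-yl}-3,4-dimethoxyphenol
Conditions: PhNEt2, 190 °C, sealed tube, Ar
Reagents that add atoms: none
Why: aromatic Claisen rearrangement ([3,3]-sigmatropic shift) to the only free ortho carbon (the other ortho and the para position are oxygen-substituted), which forms the C4–C4a bond and frees the O1 phenol.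

Step 9
Reactants: 14 2-(benzyloxy)-6-{2-[2,5-bis(benzyloxy)-3,4-dimethoxyphenyl]prop-2-en-1-yl}-3,4-dimethoxyphenol
Product: 15 (3S)-8-(benzyloxy)-3-[2,5-bis(benzyloxy)-3,4-dimethoxyphenyl]-6,7-dimethoxy-3,4-dihydro-2H-chromene
Conditions: 9-mesityl-3,6-di-tert-butyl-10-phenylacridinium tetrafluoroborate (5 mol%), chiral arenethiol 2'-sulfanyl-3,3'-bis(2,4,6-triisopropylphenyl)-1,1'-binaphthalen-2-ol (20 mol%, the enantiomer that gives (3S)-15), DCE, 450 nm LEDs, −20 °C, Ar
Reagents that add atoms: none
Why: Proposed new method: enantioselective anti-Markovnikov hydro-aryloxylation by photoredox catalysis with a chiral thiol as hydrogen-atom donor; the excited acridinium oxidises the electron-rich styrene (or the ring A phenol) of 14, the phenol oxygen closes 6-endo onto the terminal CH2 because only this mode leaves a stabilised tertiary benzylic radical at C3 (this forms O1–C2 and ring C), and that planar radical then takes a hydrogen atom from the S–H of the arenethiol inside its hydrogen-bonded binaphthyl pocket, which is the enantio-determining step and sets (3S) (arenethiol S–H is estimated at about 79 kcal/mol against about 85 for the new C–H, so back-abstraction and racemisation should be slow); the acridine radical reduces the thiyl radical and the released proton regenerates the thiol; closest known reaction type: acridinium-photoredox anti-Markovnikov hydroetherification of alkenols with achiral thiol hydrogen donors, together with enantioselective hydrogen-atom transfer from homochiral thiols to prochiral carbon radicals.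

Step 10
Reactants: 15 (3S)-8-(benzyloxy)-3-[2,5-bis(benzyloxy)-3,4-dimethoxyphenyl]-6,7-dimethoxy-3,4-dihydro-2H-chromene
Product: 17 5-[(3S)-8-hydroxy-6,7-dimethoxy-3,4-dihydro-2H-chromen-3-yl]-2,3-dimethoxycyclohexa-2,5-diene-1,4-dione, via hydroquinone 16 (not isolated)
Conditions: H2 (1 atm), 10% Pd/C, EtOAc/MeOH, rt; filter; then Ag2O (1.1 equiv), Et2O, rt
Reagents that add atoms: none
Why: hydrogenolysis of the three benzyl ethers, then oxidation of the para-hydroquinone to the quinone with Ag2O, which is expected to leave the monohydric ring A phenol alone; both operations are neutral, so the C3 centre next to the quinone is not epimerised.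

**Compound list**
1 | 2-hydroxy-3,4-dimethoxybenzaldehyde | COc1ccc(C=O)c(O)c1OC | starting material
2 | 2-(benzyloxy)-3,4-dimethoxybenzaldehyde | COc1ccc(C=O)c(OCc2ccccc2)c1OC | intermediate
3 | 2-(benzyloxy)-3,4-dimethoxyphenyl formate | COc1ccc(OC=O)c(OCc2ccccc2)c1OC | intermediate
4 | 2-(benzyloxy)-3,4-dimethoxyphenol | COc1ccc(O)c(OCc2ccccc2)c1OC | intermediate
5 | 2,3-dimethoxyphenol | COc1cccc(O)c1OC | starting material
6 | 2,3-dimethoxy-1,4-benzoquinone | COC1=C(OC)C(=O)C=CC1=O | intermediate
7 | 2,3-dimethoxybenzene-1,4-diol (2,3-dimethoxyhydroquinone) | COc1c(O)ccc(O)c1OC | intermediate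
8 | 1,4-bis(benzyloxy)-2,3-dimethoxybenzene | COc1c(OCc2ccccc2)ccc(OCc2ccccc2)c1OC | intermediate
9 | 1,4-bis(benzyloxy)-5-bromo-2,3-dimethoxybenzene | COc1c(OCc2ccccc2)cc(Br)c(OCc2ccccc2)c1OC | intermediate
10 | prop-2-yn-1-ol | C#CCO | starting material
11 | [2,5-bis(benzyloxy)-3,4-dimethoxyphenyl]magnesium bromide | COc1c(OCc2ccccc2)cc([Mg]Br)c(OCc2ccccc2)c1OC | intermediate
12 | 2-[2,5-bis(benzyloxy)-3,4-dimethoxyphenyl]prop-2-en-1-ol | C=C(CO)c1cc(OCc2ccccc2)c(OC)c(OC)c1OCc1ccccc1 | intermediate
13 | 2-(benzyloxy)-1-({2-[2,5-bis(benzyloxy)-3,4-dimethoxyphenyl]prop-2-en-1-yl}oxy)-3,4-dimethoxybenzene | C=C(COc1ccc(OC)c(OC)c1OCc1ccccc1)c1cc(OCc2ccccc2)c(OC)c(OC)c1OCc1ccccc1 | intermediate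
14 | 2-(benzyloxy)-6-{2-[2,5-bis(benzyloxy)-3,4-dimethoxyphenyl]prop-2-en-1-yl}-3,4-dimethoxyphenol | C=C(Cc1cc(OC)c(OC)c(OCc2ccccc2)c1O)c1cc(OCc2ccccc2)c(OC)c(OC)c1OCc1ccccc1 | intermediate
15 | (3S)-8-(benzyloxy)-3-[2,5-bis(benzyloxy)-3,4-dimethoxyphenyl]-6,7-dimethoxy-3,4-dihydro-2H-chromene | COc1c(OC)c(OCc2ccccc2)c([C@H]2COc3c(cc(OC)c(OC)c3OCc3ccccc3)C2)cc1OCc1ccccc1 | intermediate
16 | 2-[(3S)-8-hydroxy-6,7-dimethoxy-3,4-dihydro-2H-chromen-3-yl]-5,6-dimethoxybenzene-1,4-diol | COc1c(OC)c(O)c([C@H]2COc3c(cc(OC)c(OC)c3O)C2)cc1O | intermediate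
17 | 5-[(3S)-8-hydroxy-6,7-dimethoxy-3,4-dihydro-2H-chromen-3-yl]-2,3-dimethoxycyclohexa-2,5-diene-1,4-dione | COC1=C(OC)C(=O)C([C@H]2COc3c(cc(OC)c(OC)c3O)C2)=CC1=O | target

**Summary**
Total steps: 10 (steps 1–2 ring A phenol, steps 3–6 ring B allylic alcohol, steps 7–10 after union).
Longest linear sequence: 8 steps (5 to 17, steps 3–10).

**Steps most likely to fail**

Step 9 (the new hydroetherification). The risks are low enantioselectivity in the hydrogen-atom transfer, the hole resting on the tetra-alkoxyarene instead of driving C–O closure, and re-oxidation of product 15. The fallback sets out from 14 and comes back at 15 using known chemistry. Copper hydride catalysed enantioselective anti-Markovnikov hydroboration of the 1,1-disubstituted alkene (CuCl, DTBM-SEGPHOS in the enantiomer that gives (S), KOtBu, excess HBpin so the phenol is carried as its borate) gives, after work-up, the alkylboronate F1. Oxidation with NaBO3·4H2O gives the hydroxypropylphenol F2. Intramolecular Mitsunobu etherification (PPh3, DIAD, THF) then closes ring C to 15. In this variant the stereocentre is set in the hydrocupration and the C–O closure is conventional.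

Step 8 (Claisen rearrangement at 190 °C). The risks are thermal addition of the new phenol to the styrene (dihydrobenzofuran formation) and loss of benzyl groups. The fallback sets out from 4 and 12 and comes back at 14, bypassing 13. Alcohol 12 is converted with CBr4/PPh3 into the allylic bromide F3. The sodium phenoxide of 4 (NaH) is then C-allylated with F3 in toluene at 80 °C, where the tight ion pair favours attack through the free ortho carbon. Any O-alkylated material is 13 and can be recycled.

Step 6 (copper-catalysed carbomagnesiation with a hindered, electron-rich aryl Grignard reagent). The risks are sluggish addition and protonation of 11 back to 8. The fallback sets out from 9 and comes back at 12. Miyaura borylation (B2pin2, KOAc, PdCl2(dppf), dioxane, 90 °C) gives the aryl pinacol boronate F4. Suzuki–Miyaura coupling of F4 with commercial 2-bromoprop-2-en-1-ol (Pd(PPh3)4, K2CO3, dioxane/H2O, 80 °C) gives 12.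

**Further compounds**
F1 | step 9 | 2-(benzyloxy)-6-[(2S)-2-[2,5-bis(benzyloxy)-3,4-dimethoxyphenyl]-3-(4,4,5,5-tetramethyl-1,3,2-dioxaborolan-2-yl)propyl]-3,4-dimethoxyphenol | CC1(C)OB(C[C@@H](Cc2cc(OC)c(OC)c(OCc3ccccc3)c2O)c2cc(OCc3ccccc3)c(OC)c(OC)c2OCc2ccccc2)OC1(C)C
F2 | step 9 | 2-(benzyloxy)-6-[(2S)-2-[2,5-bis(benzyloxy)-3,4-dimethoxyphenyl]-3-hydroxypropyl]-3,4-dimethoxyphenol | OC[C@@H](Cc1cc(OC)c(OC)c(OCc2ccccc2)c1O)c1cc(OCc2ccccc2)c(OC)c(OC)c1OCc1ccccc1
F3 | step 8 | 1,4-bis(benzyloxy)-5-(3-bromoprop-1-en-2-yl)-2,3-dimethoxybenzene | C=C(CBr)c1cc(OCc2ccccc2)c(OC)c(OC)c1OCc1ccccc1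
F4 | step 6 | 2-[2,5-bis(benzyloxy)-3,4-dimethoxyphenyl]-4,4,5,5-tetramethyl-1,3,2-dioxaborolane | COc1c(OCc2ccccc2)cc(B2OC(C)(C)C(C)(C)O2)c(OCc2ccccc2)c1OC
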